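**Retrosynthetic overview**

1. Target 16 ⇐ bis-MOM ether 15 ⇐ triene 13 by a double olefin metathesis in one flask: ring-closing metathesis closes the 2H-pyran (ring D) at its CH=CH bond, and cross-metathesis with 2-methylbut-2-ene turns the 8-allyl group of ring A into the prenyl group.
2. 13 ⇐ chromone 4 + arylboronic acid 12 by a rhodium-catalysed asymmetric 1,4-addition, which forms the C2–C1' bond and sets the only stereocentre (2S).
3. 4 ⇐ 3-allyl-2,4-dihydroxyacetophenone 1 (MOM ether, enaminone, cyclisation); 12 ⇐ 5-bromo-2,4-dihydroxybenzaldehyde 5 (MOM ether, tertiary propargyl ether, semihydrogenation, Wittig methylenation, Br/Li/B exchange).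
4. Order of ring formation: rings A and B are bought; ring C is closed as the chromone in step 2 and becomes the chromanone in step 8; ring D is closed last, in step 9.
5. Enabling feature: on ring B the pyran carbon C4 sits on C5', ortho to the ether oxygen on C4', and that oxygen carries the quaternary C2(CH3)2 whose remaining bond goes to C3. A vinyl group on C5' and an O–C(CH3)2–CH=CH2 group on C4' are therefore a 1,7-diene preorganised by the arene and the gem-dimethyl group, and the prenyl group on C8 of ring A differs from an allyl group only in its terminal =C(CH3)2.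

Key step: step 9

Remark: 1 and 5 are taken as catalogue compounds; the sense of induction in step 8 is assigned by analogy with the addition of arylboronic acids to 2-cyclohexenone, and the antipodal diene ligand is used if the sense proves opposite on the chromone.

**Route**

Step 1
Reactants: 1 3-allyl-2,4-dihydroxyacetophenone
Product: 2 1-[2-hydroxy-4-(methoxymethoxy)-3-(prop-2-en-1-yl)phenyl]ethan-1-one
Conditions: MOMCl, K2CO3, acetone, 0 °C to rt
Reagents that add atoms: chloromethyl methyl ether, COCCl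
Why: Williamson-type MOM ether formation is expected only at the 4-OH, because the 2-OH is held in a hydrogen bond to the acetyl carbonyl and is not alkylated with a weak base.

Step 2
Reactants: 2 1-[2-hydroxy-4-(methoxymethoxy)-3-(prop-2-en-1-yl)phenyl]ethan-1-one
Product: 4 7-(methoxymethoxy)-8-(prop-2-en-1-yl)-4H-chromen-4-one, via enaminone 3 (not isolated)
Conditions: Me2NCH(OMe)2, toluene, 100 °C; evaporate; AcOH, 60 °C
Reagents that add atoms: N,N-dimethylformamide dimethyl acetal, COC(OC)N(C)C
Why: Condensation of the methyl ketone with the amide acetal gives the enaminone, and acid-mediated intramolecular conjugate addition of the phenol with loss of dimethylamine closes the chromone (enaminone route to chromones), acetic acid being too weak to cleave the aryl MOM ether.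

Step 3
Reactants: 5 5-bromo-2,4-dihydroxybenzaldehyde
Product: 6 5-bromo-2-hydroxy-4-(methoxymethoxy)benzaldehyde
Conditions: MOMCl, K2CO3, acetone, 0 °C to rt
Reagents that add atoms: chloromethyl methyl ether, COCCl
Why: Regioselective Williamson-type MOM protection should occur at the more acidic, non-chelated 4-OH (para to the formyl group), while the 2-OH stays hydrogen-bonded to the aldehyde.

Step 4
Reactants: 6 5-bromo-2-hydroxy-4-(methoxymethoxy)benzaldehyde
Product: 7 5-bromo-4-(methoxymethoxy)-2-[(2-methylbut-3-yn-2-yl)oxy]benzaldehyde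
Conditions: 3-chloro-3-methylbut-1-yne, K2CO3, KI (cat.), CuI (cat.), DMF, 60 °C
Reagents that add atoms: 3-chloro-3-methylbut-1-yne, CC(C)(Cl)C#C
Why: Copper-catalysed propargylic O-alkylation of the remaining phenoxide with the tertiary propargylic chloride is the standard entry to aryl 1,1-dimethylpropargyl ethers and has only one hydroxyl to choose from.

Step 5
Reactants: 7 5-bromo-4-(methoxymethoxy)-2-[(2-methylbut-3-yn-2-yl)oxy]benzaldehyde
Product: 8 5-bromo-4-(methoxymethoxy)-2-[(2-methylbut-3-en-2-yl)oxy]benzaldehyde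
Conditions: H2 (1 atm), Pd/CaCO3 poisoned with Pb(OAc)2, quinoline, EtOAc, rt
Reagents that add atoms: none
Why: Lindlar semihydrogenation should stop at the terminal alkene and leave the aryl bromide, the aldehyde and the MOM ether untouched.

Step 6
Reactants: 8 5-bromo-4-(methoxymethoxy)-2-[(2-methylbut-3-en-2-yl)oxy]benzaldehyde
Product: 9 1-bromo-5-ethenyl-2-(methoxymethoxy)-4-[(2-methylbut-3-en-2-yl)oxy]benzene
Conditions: Ph3PCH3Br, NaN(SiMe3)2, THF, 0 °C; then 8, −78 °C to 0 °C
Reagents that add atoms: methyltriphenylphosphonium bromide, C[P+](c1ccccc1)(c1ccccc1)c1ccccc1.[Br-]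
Why: Wittig methylenation with the non-stabilised ylide converts the aldehyde into the styrene, and the aryl bromide, the MOM ether and the tertiary allyl ether are inert to the ylide at low temperature.

Step 7
Reactants: 9 1-bromo-5-ethenyl-2-(methoxymethoxy)-4-[(2-methylbut-3-en-2-yl)oxy]benzene
Product: 12 {5-ethenyl-2-(methoxymethoxy)-4-[(2-methylbut-3-en-2-yl)oxy]phenyl}boronic acid, via aryllithium 10 (not isolated), via lithium triisopropoxyborate 11 (not isolated)
Conditions: B(OiPr)3, n-BuLi, toluene/THF, −78 °C (in situ trapping); then H2O, AcOH to pH 6, 0 °C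
Reagents that add atoms: triisopropyl borate, CC(C)OB(OC(C)C)OC(C)C; water, O
Why: Bromine–lithium exchange, assisted by the ortho MOM oxygen, is faster at −78 °C than attack of n-BuLi on the styrene or the borate, and the aryllithium is trapped at once as the ate complex, which mild hydrolysis converts into the boronic acid (used without storage).

Step 8
Reactants: 4 7-(methoxymethoxy)-8-(prop-2-en-1-yl)-4H-chromen-4-one; 12 {5-ethenyl-2-(methoxymethoxy)-4-[(2-methylbut-3-en-2-yl)oxy]phenyl}boronic acid
Product: 13 (2S)-2-{5-ethenyl-2-(methoxymethoxy)-4-[(2-methylbut-3-en-2-yl)oxy]phenyl}-7-(methoxymethoxy)-8-(prop-2-en-1-yl)-2,3-dihydro-4H-chromen-4-one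
Conditions: [RhCl(C2H4)2]2 (2.5 mol%), (S,S)-Ph-bod* [(1S,4S)-2,5-diphenylbicyclo[2.2.2]octa-2,5-diene] (5.5 mol%), KOH (10 mol%), 1,4-dioxane/H2O (10:1), 30 °C
Reagents that add atoms: none
Why: In this Hayashi–Miyaura reaction the Ar–Rh species formed by transmetalation inserts the chromone C2=C3 bond, the C2-symmetric chiral diene blocks one face so that the aryl group should be delivered to the face giving 2S, and protonolysis of the Rh oxa-π-allyl releases the flavanone, the isolated terminal olefins being far less reactive than the enone.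

Step 9
Reactants: 13 (2S)-2-{5-ethenyl-2-(methoxymethoxy)-4-[(2-methylbut-3-en-2-yl)oxy]phenyl}-7-(methoxymethoxy)-8-(prop-2-en-1-yl)-2,3-dihydro-4H-chromen-4-one
Product: 15 (2S)-7-(methoxymethoxy)-2-[7-(methoxymethoxy)-2,2-dimethyl-2H-chromen-6-yl]-8-(3-methylbut-2-en-1-yl)-2,3-dihydro-4H-chromen-4-one, via ring-closed allyl chromene 14 (not isolated)
Conditions: RuCl2(=CHPh)(PCy3)(H2IMes) (second-generation Grubbs catalyst, 5 mol%), 1,4-benzoquinone (10 mol%), CH2Cl2 (5 mM), 40 °C; then 2-methylbut-2-ene (excess), further catalyst (3 mol%), 40 °C, same flask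
Reagents that add atoms: 2-methylbut-2-ene, CC=C(C)C
Why: The Ru carbene loads on the unhindered styrenyl olefin of ring B, adds to the neighbouring O–C(CH3)2–CH=CH2 olefin in an intramolecular [2+2] step, and cycloreversion of the ruthenacyclobutane expels ethene and forges the C3=C4 bond (Chauvin mechanism), after which the Ru=CMe2 and Ru=CHMe carbenes formed from 2-methylbut-2-ene convert the remote 8-allyl terminus into the prenyl group with loss of propene. The closest known reaction types are the ring-closing metathesis of 2-vinylaryl allyl ethers to 2H-chromenes and the cross-metathesis of C-allyl phenols and C-allyl flavanones with 2-methylbut-2-ene to the C-prenyl compounds. The six-membered 2H-pyran ring is closed by ring-closing olefin metathesis of a 1,7-diene, a cycloaddition–cycloreversion sequence, and the ring size enforces the cis olefin. No stereocentre is created, and the C2 stereocentre from step 8 is not touched because the medium is neutral and aprotic. The step needs ring closure over oligomerisation and site selectivity among three terminal olefins: the ortho relation of the vinyl group to the ether oxygen, the gem-dimethyl group (Thorpe–Ingold effect) and high dilution secure the first, and the allyl group, remote from both ring B olefins, can only react intermolecularly with the excess trisubstituted olefin. The chromene olefin (cis-disubstituted, between an arene and a quaternary carbon) and the trisubstituted prenyl olefin are inert to further metathesis, and 1,4-benzoquinone suppresses isomerisation of the allyl group by Ru–H species.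

Step 10
Reactants: 15 (2S)-7-(methoxymethoxy)-2-[7-(methoxymethoxy)-2,2-dimethyl-2H-chromen-6-yl]-8-(3-methylbut-2-en-1-yl)-2,3-dihydro-4H-chromen-4-one
Product: 16 (2S)-7-hydroxy-2-(7-hydroxy-2,2-dimethyl-2H-chromen-6-yl)-8-(3-methylbut-2-en-1-yl)-2,3-dihydro-4H-chromen-4-one
Conditions: HCl (3 M aq.)/MeOH (1:10), 40 °C
Reagents that add atoms: none
Why: Acid-catalysed transacetalisation transfers both MOM groups to methanol as dimethoxymethane, and dilute acid without base is chosen so that the C2–O1 bond (no enolate-driven ring opening), the prenyl group and the chromene should persist.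

**Compound list**

1 | 3-allyl-2,4-dihydroxyacetophenone, 1-[2,4-dihydroxy-3-(prop-2-en-1-yl)phenyl]ethan-1-one | CC(=O)c1ccc(O)c(CC=C)c1O | starting material
2 | 1-[2-hydroxy-4-(methoxymethoxy)-3-(prop-2-en-1-yl)phenyl]ethan-1-one | CC(=O)c1ccc(OCOC)c(CC=C)c1O | intermediate
3 | (E)-3-(dimethylamino)-1-[2-hydroxy-4-(methoxymethoxy)-3-(prop-2-en-1-yl)phenyl]prop-2-en-1-one | CN(C)/C=C/C(=O)c1ccc(OCOC)c(CC=C)c1O | intermediate
4 | 7-(methoxymethoxy)-8-(prop-2-en-1-yl)-4H-chromen-4-one | O=c1ccoc2c(CC=C)c(OCOC)ccc12 | intermediate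
5 | 5-bromo-2,4-dihydroxybenzaldehyde | O=Cc1cc(Br)c(O)cc1O | starting material
6 | 5-bromo-2-hydroxy-4-(methoxymethoxy)benzaldehyde | O=Cc1cc(Br)c(OCOC)cc1O | intermediate
7 | 5-bromo-4-(methoxymethoxy)-2-[(2-methylbut-3-yn-2-yl)oxy]benzaldehyde | O=Cc1cc(Br)c(OCOC)cc1OC(C)(C)C#C | intermediate
8 | 5-bromo-4-(methoxymethoxy)-2-[(2-methylbut-3-en-2-yl)oxy]benzaldehyde | O=Cc1cc(Br)c(OCOC)cc1OC(C)(C)C=C | intermediate
9 | 1-bromo-5-ethenyl-2-(methoxymethoxy)-4-[(2-methylbut-3-en-2-yl)oxy]benzene | C=Cc1cc(Br)c(OCOC)cc1OC(C)(C)C=C | intermediate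
10 | {5-ethenyl-2-(methoxymethoxy)-4-[(2-methylbut-3-en-2-yl)oxy]phenyl}lithium | [Li]c1cc(C=C)c(OC(C)(C)C=C)cc1OCOC | intermediate
11 | lithium {5-ethenyl-2-(methoxymethoxy)-4-[(2-methylbut-3-en-2-yl)oxy]phenyl}tri(propan-2-yloxy)borate | [Li+].CC(C)O[B-](OC(C)C)(OC(C)C)c1cc(C=C)c(OC(C)(C)C=C)cc1OCOC | intermediate
12 | {5-ethenyl-2-(methoxymethoxy)-4-[(2-methylbut-3-en-2-yl)oxy]phenyl}boronic acid | OB(O)c1cc(C=C)c(OC(C)(C)C=C)cc1OCOC | intermediate
13 | (2S)-2-{5-ethenyl-2-(methoxymethoxy)-4-[(2-methylbut-3-en-2-yl)oxy]phenyl}-7-(methoxymethoxy)-8-(prop-2-en-1-yl)-2,3-dihydro-4H-chromen-4-one | C=CCc1c(OCOC)ccc2c1O[C@H](c1cc(C=C)c(OC(C)(C)C=C)cc1OCOC)CC2=O | intermediate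
14 | (2S)-7-(methoxymethoxy)-2-[7-(methoxymethoxy)-2,2-dimethyl-2H-chromen-6-yl]-8-(prop-2-en-1-yl)-2,3-dihydro-4H-chromen-4-one | C=CCc1c(OCOC)ccc2c1O[C@H](c1cc3c(cc1OCOC)OC(C)(C)C=C3)CC2=O | intermediate
15 | (2S)-7-(methoxymethoxy)-2-[7-(methoxymethoxy)-2,2-dimethyl-2H-chromen-6-yl]-8-(3-methylbut-2-en-1-yl)-2,3-dihydro-4H-chromen-4-one | CC(C)=CCc1c(OCOC)ccc2c1O[C@H](c1cc3c(cc1OCOC)OC(C)(C)C=C3)CC2=O | intermediate
16 | (2S)-7-hydroxy-2-(7-hydroxy-2,2-dimethyl-2H-chromen-6-yl)-8-(3-methylbut-2-en-1-yl)-2,3-dihydro-4H-chromen-4-one | CC(C)=CCc1c(O)ccc2c1O[C@H](c1cc3c(cc1O)OC(C)(C)C=C3)CC2=O | target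

**Step count**

Total steps: 10. Longest linear sequence: 8 steps (steps 3 to 10, from 5).

**Steps most likely to fail**

1. Step 8. The electron-rich, ortho-alkoxy arylboronic acid may transmetalate slowly and protodeboronate, and base-induced β-elimination of the enolate (opening of ring C to the chalcone phenoxide) may erode the enantiomeric purity. The fallback sets out from 9 (and uses 2) and comes back at 13; it builds the flavanone by oxa-Michael closure and resolves it. Bromine–lithium exchange of 9 (n-BuLi, THF, −78 °C) gives aryllithium 10, which adds to DMF to give lithium (dimethylamino){5-ethenyl-2-(methoxymethoxy)-4-[(2-methylbut-3-en-2-yl)oxy]phenyl}methanolate F1; aqueous work-up releases 5-ethenyl-2-(methoxymethoxy)-4-[(2-methylbut-3-en-2-yl)oxy]benzaldehyde F2. Claisen–Schmidt condensation of F2 with acetophenone 2 (KOH, EtOH, rt) should give (E)-1-[2-hydroxy-4-(methoxymethoxy)-3-(prop-2-en-1-yl)phenyl]-3-{5-ethenyl-2-(methoxymethoxy)-4-[(2-methylbut-3-en-2-yl)oxy]phenyl}prop-2-en-1-one F3. NaOAc in refluxing EtOH cyclises it to the racemic flavanone rac-2-{5-ethenyl-2-(methoxymethoxy)-4-[(2-methylbut-3-en-2-yl)oxy]phenyl}-7-(methoxymethoxy)-8-(prop-2-en-1-yl)-2,3-dihydro-4H-chromen-4-one F4. Kinetic resolution by asymmetric transfer hydrogenation (RhCl(Cp*)[(R,R)-TsDPEN], HCO2H/Et3N, EtOAc, rt) should reduce the (2R)-enantiomer to the cis alcohol (2R,4R)-2-{5-ethenyl-2-(methoxymethoxy)-4-[(2-methylbut-3-en-2-yl)oxy]phenyl}-7-(methoxymethoxy)-8-(prop-2-en-1-yl)-3,4-dihydro-2H-chromen-4-ol F5 and leave the (2S)-flavanone 13, at the cost of at most half of the material.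

2. Step 9. Cross-metathesis at the allyl group may stay incomplete, Ru–H species may move the allyl double bond into conjugation, and the styrene may react intermolecularly before the ring closes. The fallback sets out from 9 and 4 and comes back at 15; it moves both metatheses to the fragment stage and runs them separately. Ring-closing metathesis of 9 (RuCl2(=CHPh)(PCy3)(H2IMes), CH2Cl2, 40 °C) should give 6-bromo-7-(methoxymethoxy)-2,2-dimethyl-2H-chromene F6. The tertiary allyl ether is gone at this point, so Miyaura borylation (PdCl2(dppf), bis(pinacolato)diboron, KOAc, 1,4-dioxane, 80 °C) can give 2-[7-(methoxymethoxy)-2,2-dimethyl-2H-chromen-6-yl]-4,4,5,5-tetramethyl-1,3,2-dioxaborolane F7. Cross-metathesis of chromone 4 with 2-methylbut-2-ene (same Ru catalyst, 40 °C) should give 7-(methoxymethoxy)-8-(3-methylbut-2-en-1-yl)-4H-chromen-4-one F8. The Hayashi–Miyaura union of F7 and F8 under the conditions of step 8 then leads directly to 15.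

3. Step 10. Under acid the liberated 7-OH may add to the prenyl olefin (chroman formation), methanol may add to the chromene olefin, and acid-promoted opening of ring C may lower the enantiomeric purity. The fallback sets out from 13 and comes back at 16; it divides the tandem so that acid is used before the prenyl olefin exists. 13 is taken through the ring-closing metathesis alone (no 2-methylbut-2-ene) and 14 is isolated. MOM removal on 14 (HCl, MeOH, 40 °C), whose allyl group does not cyclise under acid, should give (2S)-7-hydroxy-2-(7-hydroxy-2,2-dimethyl-2H-chromen-6-yl)-8-(prop-2-en-1-yl)-2,3-dihydro-4H-chromen-4-one F9. Cross-metathesis of the free phenol F9 with 2-methylbut-2-ene (RuCl2(=CHPh)(PCy3)(H2IMes), 1,4-benzoquinone, CH2Cl2, 40 °C) then gives 16 under neutral conditions as the last step.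

**Further compounds**

F1 | step 8 | lithium (dimethylamino){5-ethenyl-2-(methoxymethoxy)-4-[(2-methylbut-3-en-2-yl)oxy]phenyl}methanolate | [Li+].[O-]C(N(C)C)c1cc(C=C)c(OC(C)(C)C=C)cc1OCOC
F2 | step 8 | 5-ethenyl-2-(methoxymethoxy)-4-[(2-methylbut-3-en-2-yl)oxy]benzaldehyde | O=Cc1cc(C=C)c(OC(C)(C)C=C)cc1OCOC
F3 | step 8 | (E)-1-[2-hydroxy-4-(methoxymethoxy)-3-(prop-2-en-1-yl)phenyl]-3-{5-ethenyl-2-(methoxymethoxy)-4-[(2-methylbut-3-en-2-yl)oxy]phenyl}prop-2-en-1-one | C=CCc1c(OCOC)ccc(C(=O)/C=C/c2cc(C=C)c(OC(C)(C)C=C)cc2OCOC)c1O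
F4 | step 8 | rac-2-{5-ethenyl-2-(methoxymethoxy)-4-[(2-methylbut-3-en-2-yl)oxy]phenyl}-7-(methoxymethoxy)-8-(prop-2-en-1-yl)-2,3-dihydro-4H-chromen-4-one | C=CCc1c(OCOC)ccc2c1OC(c1cc(C=C)c(OC(C)(C)C=C)cc1OCOC)CC2=O
F5 | step 8 | (2R,4R)-2-{5-ethenyl-2-(methoxymethoxy)-4-[(2-methylbut-3-en-2-yl)oxy]phenyl}-7-(methoxymethoxy)-8-(prop-2-en-1-yl)-3,4-dihydro-2H-chromen-4-ol | C=CCc1c(OCOC)ccc2c1O[C@@H](c1cc(C=C)c(OC(C)(C)C=C)cc1OCOC)C[C@H]2O
F6 | step 9 | 6-bromo-7-(methoxymethoxy)-2,2-dimethyl-2H-chromene | CC1(C)C=Cc2cc(Br)c(OCOC)cc2O1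
F7 | step 9 | 2-[7-(methoxymethoxy)-2,2-dimethyl-2H-chromen-6-yl]-4,4,5,5-tetramethyl-1,3,2-dioxaborolane | CC1(C)C=Cc2cc(B3OC(C)(C)C(C)(C)O3)c(OCOC)cc2O1
F8 | step 9 | 7-(methoxymethoxy)-8-(3-methylbut-2-en-1-yl)-4H-chromen-4-one | O=c1ccoc2c(CC=C(C)C)c(OCOC)ccc12
F9 | step 10 | (2S)-7-hydroxy-2-(7-hydroxy-2,2-dimethyl-2H-chromen-6-yl)-8-(prop-2-en-1-yl)-2,3-dihydro-4H-chromen-4-one | C=CCc1c(O)ccc2c1O[C@H](c1cc3c(cc1O)OC(C)(C)C=C3)CC2=O
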